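The cyclobutane is disconnected across its CH2–CH2 bond and the bond between the gem-dimethyl carbon and the acyloxy-bearing quaternary carbon, a polar [2+2] of isobutylene with 2-(angeloyloxy)acrolein. The key step exploits the 1-acyloxy-2,2-dimethyl substitution of the four-membered ring: the oxygenated ring carbon acts as an enamine carbon and the CMe2 carbon as a tertiary cation, so a chiral primary ammonium catalyst assembles the ring, sets the only stereocentre and installs the angelate in one operation. The formyl carbon of the adduct becomes C-2 of the quinone ring: alkyne homologation and Dötz benzannulation then build the naphthazarin bicycle from open-chain carbons.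

Key step: step 4

Assumption: the catalyst of step 4, the triamine N-(2-amino-3-phenylpropyl)-4-methyl-1-(pyrrolidin-1-yl)pentan-2-amine (NC(Cc1ccccc1)CNC(CC(C)C)CN1CCCC1, stereocentres left unspecified in the SMILES; from Phe-Leu pyrrolidide, both residues of the same hand, by LiAlH4 reduction), is treated as a known catalyst and not counted among the steps; the enantiomer that furnishes the (R)-aldehyde is the one used.

Step 1
Reactants: 1 angelic acid [(Z)-2-methylbut-2-enoic acid]
Product: 2 angeloyl chloride [(Z)-2-methylbut-2-enoyl chloride]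
Conditions: 1-chloro-N,N,2-trimethylprop-1-en-1-amine (1.05 equiv), CH2Cl2, 0 °C to rt
Reagents that add atoms: 1-chloro-N,N,2-trimethylprop-1-en-1-amine (Ghosez's reagent), CC(C)=C(Cl)N(C)C
Why: Acid chloride formation with an α-chloroenamine runs under neutral conditions without HCl or a nucleophilic catalyst, so the Z geometry should be kept; the solution is used directly.

Step 2
Reactants: 3 2,2-dimethyl-1,3-dioxan-5-one; 2 angeloyl chloride
Product: 5 2,2-dimethyl-4H-1,3-dioxin-5-yl (Z)-2-methylbut-2-enoate, via potassium enolate 4 (not isolated)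
Conditions: KHMDS, THF, −78 °C; then 2, −78 to −20 °C
Reagents that add atoms: none
Why: The potassium enolate of the symmetric ketone should O-acylate with the acid chloride at low temperature (enol ester formation), and the absence of amine or DMAP avoids Z to E isomerisation and ketene formation.

Step 3
Reactants: 5 2,2-dimethyl-4H-1,3-dioxin-5-yl (Z)-2-methylbut-2-enoate
Product: 6 3-oxoprop-1-en-2-yl (Z)-2-methylbut-2-enoate [2-(angeloyloxy)acrolein]
Conditions: toluene, 110 °C, BHT (trace), argon sweep
Reagents that add atoms: none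
Why: Retro-hetero-Diels–Alder reaction of the 4H-1,3-dioxin expels acetone under neutral thermal conditions and should leave the angelate untouched.

Step 4
Reactants: 6 3-oxoprop-1-en-2-yl (Z)-2-methylbut-2-enoate; 7 isobutylene (2-methylpropene)
Product: 8 (R)-1-formyl-2,2-dimethylcyclobutyl (Z)-2-methylbut-2-enoate
Conditions: 7 (excess, condensed), triamine·2.6 Tf2NH (20 mol %) of the appropriate hand, EtNO2, −20 °C to rt, sealed vessel
Reagents that add atoms: none
Why: The primary amine of the catalyst condenses with 6 to an α-acyloxy iminium ion, to whose β-CH2 the CH2 terminus of 7 adds in the Markovnikov sense, giving a tertiary carbocation paired with an enamine; collapse of this 1,4-dipole through the acyloxy-bearing enamine carbon closes the ring, and hydrolysis releases 8 and the catalyst. The closest known reaction type is the chiral ammonium salt catalysed stepwise [2+2] cycloaddition of α-acyloxyacroleins with unactivated tri- and 1,1-disubstituted alkenes. The four-membered ring closes in a 4-exo mode, the enamine carbon (its C=C exocyclic to the forming ring) attacking the trigonal cationic CMe2 carbon. The single new stereocentre, the quaternary C–O carbon, is created in this ring closure, and its face is dictated by the catalyst, whose ammonium arms bind the acyloxy carbonyl and shield one enamine face. The step needs head-to-head regioselectivity, secured by the polarity match (nucleophilic alkene CH2 to the electrophilic β-carbon, tertiary cation to the enamine carbon), and chemoselectivity for the enal over the angelate C=C, secured because only the aldehyde is activated as an iminium ion.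

Step 5
Reactants: 8 (R)-1-formyl-2,2-dimethylcyclobutyl (Z)-2-methylbut-2-enoate
Product: 9 (R)-1-ethynyl-2,2-dimethylcyclobutyl (Z)-2-methylbut-2-enoate
Conditions: dimethyl (1-diazo-2-oxopropyl)phosphonate, NaOMe (1 equiv), THF, −78 °C; then 8, −78 °C to rt
Reagents that add atoms: dimethyl (1-diazo-2-oxopropyl)phosphonate (Ohira–Bestmann reagent), CC(=O)C(=[N+]=[N-])P(=O)(OC)OC
Why: Seyferth–Gilbert homologation with the preformed diazomethylphosphonate anion (no methanol solvent, no free methoxide) should give the diazoalkene, then N2 loss and 1,2-H shift to the terminal alkyne; the quaternary stereocentre is not enolisable and is not touched.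

Step 6
Reactants: 10 hydroquinone
Product: 11 1,4-bis(methoxymethoxy)benzene
Conditions: MOMCl, i-Pr2NEt, CH2Cl2, 0 °C to rt
Reagents that add atoms: chloromethyl methyl ether (MOMCl), COCCl
Why: Standard O-alkylation of both phenols gives acetal protecting groups that direct ortho-lithiation and can be removed by mild acid at the end.

Step 7
Reactants: 11 1,4-bis(methoxymethoxy)benzene
Product: 14 pentacarbonyl{[2,5-bis(methoxymethoxy)phenyl](methoxy)methylidene}chromium(0), via aryllithium 12 (not isolated), via lithium acylchromate 13 (not isolated)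
Conditions: n-BuLi, THF, 0 °C; Cr(CO)6, 0 °C to rt; then Me3OBF4, CH2Cl2, 0 °C
Reagents that add atoms: hexacarbonylchromium, O=C=[Cr](=C=O)(=C=O)(=C=O)(=C=O)=C=O; trimethyloxonium tetrafluoroborate, C[O+](C)C.F[B-](F)(F)F
Why: Fischer carbene synthesis: MOM-directed ortho-lithiation (all four ring positions are equivalent), addition of the aryllithium to a CO ligand and O-methylation of the acylchromate.

Step 8
Reactants: 9 (R)-1-ethynyl-2,2-dimethylcyclobutyl (Z)-2-methylbut-2-enoate; 14 pentacarbonyl{[2,5-bis(methoxymethoxy)phenyl](methoxy)methylidene}chromium(0)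
Product: 16 (R)-1-[5,8-bis(methoxymethoxy)-1,4-dioxo-1,4-dihydronaphthalen-2-yl]-2,2-dimethylcyclobutyl (Z)-2-methylbut-2-enoate, via methoxynaphthol 15 (not isolated)
Conditions: THF (degassed), 55 °C; then air, rt; then CAN, MeCN/H2O, 0 °C
Reagents that add atoms: water, O
Why: Dötz benzannulation (alkyne insertion, CO insertion to a vinylketene, 6π electrocyclisation onto the free ortho position, tautomerisation) should give the 4-methoxy-1-naphthol, which CAN oxidises to the quinone with loss of methanol; the orientation of alkyne insertion is irrelevant because both flanking carbons become C=O, and the stereocentre is a spectator.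

Step 9
Reactants: 16 (R)-1-[5,8-bis(methoxymethoxy)-1,4-dioxo-1,4-dihydronaphthalen-2-yl]-2,2-dimethylcyclobutyl (Z)-2-methylbut-2-enoate
Product: 17 (R)-1-(5,8-dihydroxy-1,4-dioxo-1,4-dihydronaphthalen-2-yl)-2,2-dimethylcyclobutyl (Z)-2-methylbut-2-enoate (target, CNP0326301.1)
Conditions: aq HCl (3 M), THF, rt
Reagents that add atoms: none
Why: Acid hydrolysis of the two aryl MOM acetals, helped by hydrogen bonding to the peri carbonyls, should leave the tertiary ester (its cation is destabilised by the quinone) and the angelate intact; the product is the naphthazarin, whose 2- and 6-substituted tautomers are one compound.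

Compound list
1 | angelic acid, (Z)-2-methylbut-2-enoic acid | C/C=C(/C)C(=O)O | starting material
2 | angeloyl chloride, (Z)-2-methylbut-2-enoyl chloride | C/C=C(/C)C(=O)Cl | intermediate
3 | 2,2-dimethyl-1,3-dioxan-5-one | CC1(C)OCC(=O)CO1 | starting material
4 | potassium 2,2-dimethyl-4H-1,3-dioxin-5-olate (enolate of 3, not isolated) | CC1(C)OCC([O-])=CO1.[K+] | intermediate
5 | 2,2-dimethyl-4H-1,3-dioxin-5-yl (Z)-2-methylbut-2-enoate | C/C=C(/C)C(=O)OC1=COC(C)(C)OC1 | intermediate
6 | 3-oxoprop-1-en-2-yl (Z)-2-methylbut-2-enoate, 2-(angeloyloxy)acrolein | C/C=C(/C)C(=O)OC(=C)C=O | intermediate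
7 | isobutylene, 2-methylpropene | CC(C)=C | starting material
8 | (R)-1-formyl-2,2-dimethylcyclobutyl (Z)-2-methylbut-2-enoate | C/C=C(/C)C(=O)O[C@]1(C=O)CCC1(C)C | intermediate
9 | (R)-1-ethynyl-2,2-dimethylcyclobutyl (Z)-2-methylbut-2-enoate | C/C=C(/C)C(=O)O[C@]1(C#C)CCC1(C)C | intermediate
10 | hydroquinone | Oc1ccc(O)cc1 | starting material
11 | 1,4-bis(methoxymethoxy)benzene | COCOc1ccc(OCOC)cc1 | intermediate
12 | [2,5-bis(methoxymethoxy)phenyl]lithium (not isolated) | [Li]c1cc(OCOC)ccc1OCOC | intermediate
13 | lithium pentacarbonyl[2,5-bis(methoxymethoxy)benzoyl]chromate (not isolated) | [Li+].[O-]C(c1cc(OCOC)ccc1OCOC)=[Cr](=C=O)(=C=O)(=C=O)(=C=O)=C=O | intermediate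
14 | pentacarbonyl{[2,5-bis(methoxymethoxy)phenyl](methoxy)methylidene}chromium(0) | COC(c1cc(OCOC)ccc1OCOC)=[Cr](=C=O)(=C=O)(=C=O)(=C=O)=C=O | intermediate
15 | (R)-1-[1-hydroxy-4-methoxy-5,8-bis(methoxymethoxy)naphthalen-2-yl]-2,2-dimethylcyclobutyl (Z)-2-methylbut-2-enoate (not isolated) | C/C=C(/C)C(=O)O[C@]1(c2cc(OC)c3c(OCOC)ccc(OCOC)c3c2O)CCC1(C)C | intermediate
16 | (R)-1-[5,8-bis(methoxymethoxy)-1,4-dioxo-1,4-dihydronaphthalen-2-yl]-2,2-dimethylcyclobutyl (Z)-2-methylbut-2-enoate | C/C=C(/C)C(=O)O[C@]1(C2=CC(=O)c3c(OCOC)ccc(OCOC)c3C2=O)CCC1(C)C | intermediate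
17 | (R)-1-(5,8-dihydroxy-1,4-dioxo-1,4-dihydronaphthalen-2-yl)-2,2-dimethylcyclobutyl (Z)-2-methylbut-2-enoate | C/C=C(/C)C(=O)O[C@]1(C2=CC(=O)c3c(O)ccc(O)c3C2=O)CCC1(C)C | target

Total step count: 9. Longest linear sequence: 7 steps (steps 1, 2, 3, 4, 5, 8, 9); steps 6 and 7 form the convergent branch to the carbene complex.

Steps most likely to fail

Step 4. The tertiary cation may lose a proton before ring closure (open-chain ene-type aldehyde), the aliphatic unsaturated acyloxy group may slow iminium turnover or lower the facial selectivity of the ring closure, and the acidic salt may isomerise the Z double bond. The fallback carries an aroyl group of the kind established for this cycloaddition through the ring formation and exchanges it afterwards. It sets out from 3 and 7 and comes back at 9. Enolate O-acylation of 3 with 4-fluorobenzoyl chloride (KHMDS, THF, −78 °C) should give 2,2-dimethyl-4H-1,3-dioxin-5-yl 4-fluorobenzoate F1, and thermolysis in toluene should give 3-oxoprop-1-en-2-yl 4-fluorobenzoate F2. The same ammonium-catalysed [2+2] with 7 should give (R)-1-formyl-2,2-dimethylcyclobutyl 4-fluorobenzoate F3, a crystalline ester whose enantiopurity could be raised by recrystallisation. Seyferth–Gilbert homologation as in step 5 should give (R)-1-ethynyl-2,2-dimethylcyclobutyl 4-fluorobenzoate F4, and DIBAL-H (CH2Cl2, −78 °C) should remove the aroyl group to give (R)-1-ethynyl-2,2-dimethylcyclobutan-1-ol F5. Its lithium alkoxide (LiHMDS, THF, −78 °C) is acylated with 2 without amine catalyst to give 9.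

Step 5. The transient alkoxide formed next to the tertiary ester may trigger a 1,2-acyl shift or loss of the angeloyl group before olefination is complete. The fallback avoids anionic oxygen intermediates; it sets out from 8 and comes back at 9. Dibromo-olefination under neutral Corey–Fuchs conditions (CBr4, PPh3, Zn, CH2Cl2, 0 °C) should give (S)-1-(2,2-dibromoethenyl)-2,2-dimethylcyclobutyl (Z)-2-methylbut-2-enoate F6 (same spatial arrangement as 8; the descriptor changes with the CIP priorities). Palladium-catalysed hydrogenolysis of the E bromine (Bu3SnH, Pd(PPh3)4 cat., benzene, rt) should give (S)-1-[(Z)-2-bromoethenyl]-2,2-dimethylcyclobutyl (Z)-2-methylbut-2-enoate F7, and anti elimination with TBAF in DMF should give 9.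

Step 8. The chromium vinylcarbene or vinylketene may be diverted by the neighbouring acyloxy group or its C=C (lactone or cyclopropane formation) instead of cyclising onto the arene, and insertion of the hindered alkyne may be slow. The fallback runs the benzannulation on a silyl ether and acylates afterwards; it sets out from 9 and comes back at 15, which is oxidised with CAN to 16 as in step 8. DIBAL-H cleaves the ester of 9 to (R)-1-ethynyl-2,2-dimethylcyclobutan-1-ol F5, and TESOTf/2,6-lutidine gives triethyl{[(R)-1-ethynyl-2,2-dimethylcyclobutyl]oxy}silane F8. Benzannulation with 14 (THF, 55 °C, then air) should give 2-[(R)-2,2-dimethyl-1-(triethylsilyloxy)cyclobutyl]-4-methoxy-5,8-bis(methoxymethoxy)naphthalen-1-ol F9, and TBAF should give 2-[(R)-1-hydroxy-2,2-dimethylcyclobutyl]-4-methoxy-5,8-bis(methoxymethoxy)naphthalen-1-ol F10. Double acylation of the dilithium salt (LiHMDS 2.2 equiv, then 2, THF, −78 °C) should give 2-[(R)-1-{[(Z)-2-methylbut-2-enoyl]oxy}-2,2-dimethylcyclobutyl]-4-methoxy-5,8-bis(methoxymethoxy)naphthalen-1-yl (Z)-2-methylbut-2-enoate F11. Selective methanolysis of the aryl ester (K2CO3, MeOH, 0 °C) should then return 15.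

Further compounds
F1 | step 4 | 2,2-dimethyl-4H-1,3-dioxin-5-yl 4-fluorobenzoate | O=C(OC1=COC(C)(C)OC1)c1ccc(F)cc1
F2 | step 4 | 3-oxoprop-1-en-2-yl 4-fluorobenzoate | O=CC(=C)OC(=O)c1ccc(F)cc1
F3 | step 4 | (R)-1-formyl-2,2-dimethylcyclobutyl 4-fluorobenzoate | O=C(O[C@]1(C=O)CCC1(C)C)c1ccc(F)cc1
F4 | step 4 | (R)-1-ethynyl-2,2-dimethylcyclobutyl 4-fluorobenzoate | O=C(O[C@]1(C#C)CCC1(C)C)c1ccc(F)cc1
F5 | step 4 | (R)-1-ethynyl-2,2-dimethylcyclobutan-1-ol | O[C@]1(C#C)CCC1(C)C
F6 | step 5 | (S)-1-(2,2-dibromoethenyl)-2,2-dimethylcyclobutyl (Z)-2-methylbut-2-enoate | C/C=C(/C)C(=O)O[C@]1(C=C(Br)Br)CCC1(C)C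
F7 | step 5 | (S)-1-[(Z)-2-bromoethenyl]-2,2-dimethylcyclobutyl (Z)-2-methylbut-2-enoate | C/C=C(/C)C(=O)O[C@]1(/C=C\Br)CCC1(C)C
F8 | step 8 | triethyl{[(R)-1-ethynyl-2,2-dimethylcyclobutyl]oxy}silane | CC[Si](CC)(CC)O[C@]1(C#C)CCC1(C)C
F9 | step 8 | 2-[(R)-2,2-dimethyl-1-(triethylsilyloxy)cyclobutyl]-4-methoxy-5,8-bis(methoxymethoxy)naphthalen-1-ol | CC[Si](CC)(CC)O[C@]1(c2cc(OC)c3c(OCOC)ccc(OCOC)c3c2O)CCC1(C)C
F10 | step 8 | 2-[(R)-1-hydroxy-2,2-dimethylcyclobutyl]-4-methoxy-5,8-bis(methoxymethoxy)naphthalen-1-ol | O[C@]1(c2cc(OC)c3c(OCOC)ccc(OCOC)c3c2O)CCC1(C)C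
F11 | step 8 | 2-[(R)-1-{[(Z)-2-methylbut-2-enoyl]oxy}-2,2-dimethylcyclobutyl]-4-methoxy-5,8-bis(methoxymethoxy)naphthalen-1-yl (Z)-2-methylbut-2-enoate | C/C=C(/C)C(=O)O[C@]1(c2cc(OC)c3c(OCOC)ccc(OCOC)c3c2OC(=O)/C(C)=C\C)CCC1(C)C
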